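From 6.00 d to 10.0 d the north run's isomer grew faster than its target, by a factor of 2.16 against 1.27. So your hunch that isomer comes from target fits the readings, and we can give you a clock for it.

| flask | starting material | second substrate | free enzyme | temperature | remark | time |
|---|---|---|---|---|---|---|
| south-west | 0.010 M | 0.015 M (fed, over 3.0 d) | 1 µM | 5 °C | run made earlier; the fed solution adds 1.0 times the starting volume |  |
| north | 0.010 M | 0.015 M (fed, over 3.0 d) | 4 µM | 25 °C | run made earlier; the fed solution adds 1.0 times the starting volume |  |
| west | 0.020 M | 0.015 M (fed, over 3.0 d) | 2 µM | 5 °C | run made earlier; the fed solution adds 1.0 times the starting volume |  |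
| red | 0.010 M | 0.0150 M (fed, over 3.0 d) | 2.0 µM | 25 °C | the fed solution adds 1.0 times the starting volume | 12 d |
| teal | 0.010 M | 0.0150 M (fed, over 3.0 d) | 2.0 µM | 40 °C | the fed solution adds 1.0 times the starting volume | 12 d |
| amber | 0.010 M | 0.0150 M (fed, over 3.0 d) | 2.0 µM | 10 °C | the fed solution adds 1.0 times the starting volume | 12 d |

| run | time / d | target / % | isomer of the product / % |
|---|---|---|---|
| south-west | 6.00 | 1.3 | 0 |
| south-west | 10.0 | 1.4 | 0.5 |
| south-west | 15.0 | 1.4 | 0.5 |
| south-west | 20.0 | 3.2 | 0 |
| south-west | 25.0 | 2.9 | 0 |
| north | 2.08 | 11.5 | 1.1 |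
| north | 4.00 | 18.5 | 3.2 |
| north | 6.00 | 24.5 | 4.4 |
| north | 8.00 | 28.4 | 7.2 |
| north | 10.0 | 31.0 | 9.5 |
| west | 6.00 | 1.1 | 0.6 |
| west | 10.0 | 2.2 | 0.4 |
| west | 15.0 | 2.7 | 0.3 |
| west | 20.0 | 4.0 | 0 |
| west | 25.0 | 4.1 | 0.1 |

(each reading ± 0.3 percentage points)

- charges are per starting volume, the dose included; the dosed solution carries all of it
- the analysis behind the earlier runs scatters by 0.3 percentage points, standard deviation

* the flask that comes out highest in share of target in all that became target or isomer of the product, or "all alike" when all lie within 1.5 percentage points (red / teal / amber / all alike)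
* share of target in all that became target or isomer of the product, red
* share of target in all that became target or isomer of the product, teal
* share of target in all that became target or isomer of the product, amber

Take the balance of starting material, the reagent charged in the smaller amount (0.010 M against 0.0150 M of second substrate): we assume that what leaves it ends as target, and that target goes on to isomer. If product is made fairly steadily, its mean age is half the run time. We therefore define the ageing rate as the isomer's share of product divided by that mean age, which north gives at 10.0 d as 0.0469 d⁻¹. Its 6.00 d reading gives 0.0507 d⁻¹. Ageing rate times half the run time is the ageing number, which we take as the isomer's share while that number is small, and at a given temperature we reckon it without the enzyme charge.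

For red, at north's temperature, the number is 0.281, so we reckon a target share of 71.9%. Target per µM at 6.00 d, north over south-west, reads 4.71 across 5 °C to 25 °C. If isomerisation scales by that same factor per degree, we reckon that teal ages at 0.150 d⁻¹, with number 0.900. That is too large for the rule, so we give teal no figure, only last place. Amber, the coldest, we put first.

The forecast says amber, with red 80%, teal 40% and amber 96%, adding: "This is uncertain because of possible reversibility and enzyme decay".

The flasks give amber highest: red 75.0%, teal 62.4%, amber 95.0%.

    free enzyme → unfolded enzyme (k = 2.98 × 10⁻⁶ min⁻¹, Ea = 259 kJ mol⁻¹)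
    starting material + free enzyme ⇌ first complex (K = 79.9 M⁻¹, k = 4080 M⁻¹ min⁻¹, Ea = 46.0 kJ mol⁻¹, ΔH = −3.00 kJ mol⁻¹)
    first complex ⇌ loaded enzyme + first product (K = 0.00492 M, k = 2.11 min⁻¹, Ea = 84.0 kJ mol⁻¹, ΔH = −40.0 kJ mol⁻¹)
    second substrate + loaded enzyme ⇌ second complex (K = 320 M⁻¹, k = 3690 M⁻¹ min⁻¹, Ea = 40.0 kJ mol⁻¹, ΔH = −2.00 kJ mol⁻¹)
    second complex → free enzyme + target (k = 4.68 min⁻¹, Ea = 82.0 kJ mol⁻¹)
    target ⇌ isomer of the product (K = 0.605, k = 3.07 × 10⁻⁴ min⁻¹, Ea = 96.0 kJ mol⁻¹, ΔH = −2.00 kJ mol⁻¹)
    free enzyme → spent catalyst (k = 3.95 × 10⁻⁴ min⁻¹, Ea = 105 kJ mol⁻¹)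
    second substrate → decomposed reagent (k = 1.98 × 10⁻⁴ min⁻¹, Ea = 97.0 kJ mol⁻¹)
    (constants at 40 °C)

Teal has come to rest, with 97.4% of its catalyst spent; red and amber have not. Left ten times as long, teal stays at 62.3%, while red falls to 61.4% and amber to 71.4%. In teal, target and isomer relax towards each other, both ways together, with a half-life of 0.591 d, short against 12 d, and teal ends with 21.2% of target to 12.8% of isomer.

The neighbour of teal charged with 8.00 µM has teal's temperature and time, and we reckon the ageing rate without the enzyme charge, so it carries teal's number, 0.900, and should match teal's share. It gives 62.3%, with target at 44.5% against teal's 21.2%.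

The numbers in the tables were computed for substances that don't exist, noise included.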